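The larch flask cannot hold more target than the 100 mM of substrate charged to it, and that ceiling is my first bound on the share asked for.

| flask | substrate | reagent | target | time |
|---|---|---|---|---|
| elm | 200 mM | 500 mM |  |  |
| oak | 100 mM | 400 mM |  |  |
| ash | 200 mM | 500 mM | 100 mM |  |
| alder | 200 mM | 1000 mM |  |  |
| larch | 100 mM | 1500 mM |  | 12 min |

| run | time / min | [target] / mM |
|---|---|---|
| elm run | 0.91 | 18.8 |
| elm run | 2.8 | 47.3 |
| elm run | 5.3 | 69.1 |
| elm run | 8.4 | 84.1 |
| elm run | 12 | 91.7 |
| oak run | 0.91 | 8.3 |
| oak run | 2.8 | 20.8 |
| oak run | 5.3 | 32.7 |
| oak run | 8.4 | 40.7 |
| oak run | 12 | 45.9 |
| ash run | 0.91 | 113.8 |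
| ash run | 2.8 | 134.1 |
| ash run | 5.3 | 145.3 |
| ash run | 8.4 | 150.4 |
| ash run | 12 | 150.4 |
| alder run | 0.91 | 35.8 |
| alder run | 2.8 | 76.4 |
| alder run | 5.3 | 95.9 |
| alder run | 8.4 | 97.2 |
| alder run | 12 | 87.5 |

(readings scatter by 0.6 mM)

- Overall: substrate + reagent -> target.
- Constant volume, constant temperature.
- What is held in complexes is read along with the free species.
- An order is taken over about fifteen percent of the charge, up and down.

- how the opening rate goes with [reagent] round the charge of the elm run: the exponent of the rate at two percent of substrate gone to target
- how the opening rate goes with [substrate] round the charge of the elm run: the exponent of the rate at two percent of substrate gone to target (one fixed amount of target, the same in the runs compared)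
- target in the larch run at 12 min, as a share of the substrate charged

To tighten that bound I need a rate of loss. By its first reading the elm run makes target at 20.7 mM min⁻¹. The ash run has the same charge plus 100 mM of target, yet it gains 15.2 mM min⁻¹, which is less. I put the whole difference in rate down to loss of target, which is my assumption, and divide the added target by it. This gives 18.2 min at 500 mM of reagent. I call it the target lifetime, the time a stock of target lasts at its opening rate of loss. It is a reading, and the first ash reading puts about 0.659 mM min⁻¹ of scatter on the difference.

The alder run has twice the reagent of the elm run and makes 1.90 times the target by its first reading. So I take making as first order in [reagent]. By its first reading the oak run makes 0.441 of the elm run's target, on a product of charges 0.400 of the elm run's, so I take making as first order in [substrate] too. That the loss is first order in [reagent] is my assumption. Larch holds 15.0 times as much reagent as substrate, so I treat both steps as pseudo-first-order. Its target lifetime is 6.07 min, and its substrate lifetime, scaled from the elm rate, is 3.23 min.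

Now the bracket for larch, which holds on these two lifetimes. By 12 min a share 97.6% of the substrate has turned, and each portion of target made survives at least 13.8%, so their product, 13.5%, is my lower bound. For the upper bound I cut the time at 6.00 min. Target made before the cut survives at most 37.2%, and substrate unturned at the cut is 15.6%, so the sum is 52.8%. Running the two lifetimes in series gives my figure, 24.4%.

The forecast gives 30% for the larch share, inside the bracket and above my figure, with orders 1 in reagent and 0.85 in substrate. Its ground is “Decay at 0.07–0.1 per min then leaves about 30% of the charge”. My loss of target in larch is 0.165 min⁻¹.

The larch flask gives 23.9% at 12 min, and round the charge of the elm run the orders are 1.0 in reagent and 1.0 in substrate.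

    substrate + reagent ⇌ target + by-product (0.2442 L mol⁻¹ min⁻¹, 1.458 L mol⁻¹ min⁻¹)
    reagent + by-product ⇌ reagent-by-product salt, settled at all times (124.0 L mol⁻¹)
    target + reagent → side product (0.1266 L mol⁻¹ min⁻¹)

The ash run's rate is 0.72 of the elm run's, both taken where the same amount has been made. Scaled by reagent, the target lifetime carries over to the alder run: at 1000 mM of reagent it is 9.10 min, beside a substrate lifetime of 4.84 min. In series on 200 mM of substrate, they give 78.5 mM at 12 min. The alder reading there is 87.5 mM.

The runs are simulated for an exercise; the scatter is artificial.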